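**Retrosynthetic overview**
1. The (2′E,4′E,6′E)-trienoate is cut at its C3′–C4′ σ-bond, which lies between the C2′=C3′ and C4′=C5′ alkenes: Heck vinylation of a core acrylate with a (1E,3E,5R)-dienyl iodide. The enabling feature is the terminal acrylate C2′=C3′, conjugated to the ester C1′=O on O–C4 of the six-membered ring, the only monosubstituted electron-poor alkene of the precursor.
2. Core acrylate ⇐ bicyclic enone: C4–O by γ-hydroxylation of the C2-silyloxy diene C2=C3–C3a=C4 (axial, syn to the C7a methyl); C1 side chain by α′-alkylation.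
3. Five-membered ring (closed second) by aldol condensation of a 1,4-diketone; six-membered ring (closed first) by catalytic asymmetric Diels–Alder reaction of a 1-silyloxybutadiene with tert-butyl (E)-3-methyl-4-oxobut-2-enoate, which sets C7 and the quaternary C7a.
4. Dienyl iodide ⇐ auxiliary-controlled methylation (C8′), Wittig olefination (C6′=C7′), Takai iodo-olefination (C4′=C5′).
5. After the union only acidolysis (tert-butyl ester, silyl ether) and oxidation of the allylic alcohol to the enal remain.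

Key step: step 22

Remark: unprimed locants follow indene numbering of the core and primed locants the decatrienoyl chain; the facial sense of the catalysed cycloaddition in step 4 is assumed from the accepted model for α-substituted enals with this catalyst class, and the mirror-image catalyst is used if it proves opposite.

**Route**

Step 1
Reactants: 1 1,1-dimethoxypropan-2-one; 2 tert-butyl 2-(diethoxyphosphoryl)acetate
Product: 3 tert-butyl (2E)-4,4-dimethoxy-3-methylbut-2-enoate
Conditions: NaH, THF, 0 °C → rt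
Reagents that add atoms: none
Why: Horner–Wadsworth–Emmons olefination of the ketone, expected to favour the E isomer (ester trans to the bulkier acetal carbon), the minor Z isomer being removed by chromatography.

Step 2
Reactants: 3 tert-butyl (2E)-4,4-dimethoxy-3-methylbut-2-enoate
Product: 4 tert-butyl (2E)-3-methyl-4-oxobut-2-enoate
Conditions: Amberlyst-15, acetone/H2O, rt
Reagents that add atoms: water (O)
Why: acid-catalysed acetal hydrolysis mild enough to spare the tert-butyl ester, the E-configured aldehyde being the stable isomer.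

Step 3
Reactants: 5 (2E)-but-2-enal
Product: 6 [(1E)-buta-1,3-dien-1-yloxy](tert-butyl)dimethylsilane
Conditions: TBSOTf, Et3N, Et2O, 0 °C → rt
Reagents that add atoms: tert-butyldimethylsilyl trifluoromethanesulfonate (CC(C)(C)[Si](C)(C)OS(=O)(=O)C(F)(F)F)
Why: O-silylation of the enal followed by γ-deprotonation (vinylogous soft enolisation) gives the 1-silyloxy diene, the E isomer being favoured.

Step 4
Reactants: 4 tert-butyl (2E)-3-methyl-4-oxobut-2-enoate; 6 [(1E)-buta-1,3-dien-1-yloxy](tert-butyl)dimethylsilane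
Product: 7 tert-butyl (1R,5R,6S)-5-[(tert-butyldimethylsilyl)oxy]-6-formyl-6-methylcyclohex-3-ene-1-carboxylate
Conditions: protonated (S)-B-(o-tolyl)oxazaborolidine [from (S)-α,α-diphenylprolinol, tri(o-tolyl)boroxine, HNTf2] (20 mol %), CH2Cl2, −78 °C
Reagents that add atoms: none
Why: catalytic asymmetric Diels–Alder reaction of an α-substituted enal, in which the boron-bound formyl group has one face shielded (absolute configuration at C6 and C1), the unsubstituted diene terminus bonds to the ester-bearing carbon β to the activated formyl group so that the silyloxy carbon ends up next to the quaternary carbon, suprafacial addition to the E alkene places methyl and ester cis, and formyl-endo addition places OSi cis to CHO (this last centre is erased in step 8).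

Step 5
Reactants: 7 tert-butyl (1R,5R,6S)-5-[(tert-butyldimethylsilyl)oxy]-6-formyl-6-methylcyclohex-3-ene-1-carboxylate
Product: 8 tert-butyl (1R,2S,3R)-3-[(tert-butyldimethylsilyl)oxy]-2-formyl-2-methylcyclohexane-1-carboxylate
Conditions: H2 (1 atm), Pd/C (palladium on carbon), EtOAc, rt
Reagents that add atoms: none
Why: heterogeneous hydrogenation of the cis-disubstituted ring alkene, which leaves the neopentyl aldehyde, silyl ether and ester untouched and changes no stereocentre.

Step 6
Reactants: 8 tert-butyl (1R,2S,3R)-3-[(tert-butyldimethylsilyl)oxy]-2-formyl-2-methylcyclohexane-1-carboxylate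
Product: 10 tert-butyl (3aS,4R,7aR)-2-hydroxy-3a-methyloctahydro-1-benzofuran-4-carboxylate (lactol; both anomers), via methyl enol ether 9 (not isolated)
Conditions: Ph3P(CH2OMe)Cl, KN(SiMe3)2, THF, 0 °C → rt; then aq. HF, MeCN, rt
Reagents that add atoms: (methoxymethyl)triphenylphosphonium chloride (COC[P+](c1ccccc1)(c1ccccc1)c1ccccc1.[Cl-]); water (O)
Why: Wittig methoxymethylenation of the non-enolisable aldehyde, after which aqueous HF hydrolyses the enol ether and removes the silyl group and the cis γ-hydroxy aldehyde closes to the lactol without touching a ring stereocentre.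

Step 7
Reactants: 10 tert-butyl (3aS,4R,7aR)-2-hydroxy-3a-methyloctahydro-1-benzofuran-4-carboxylate
Product: 11 tert-butyl (1R,2S,3R)-3-hydroxy-2-(2-hydroxypropyl)-2-methylcyclohexane-1-carboxylate (both carbinol epimers)
Conditions: MeMgBr (3 equiv), THF, −20 °C → rt
Reagents that add atoms: methylmagnesium bromide (C[Mg]Br)
Why: Grignard addition to the open hydroxy-aldehyde tautomer of the lactol, the hindered tert-butyl ester being inert; the new carbinol centre is formed unselectively and is erased in step 8.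

Step 8
Reactants: 11 tert-butyl (1R,2S,3R)-3-hydroxy-2-(2-hydroxypropyl)-2-methylcyclohexane-1-carboxylate
Product: 12 tert-butyl (1R,2S)-2-methyl-3-oxo-2-(2-oxopropyl)cyclohexane-1-carboxylate
Conditions: DMP, CH2Cl2, rt
Reagents that add atoms: none
Why: Dess–Martin oxidation of both secondary alcohols to the 1,4-diketone under neutral conditions that do not epimerise the ester-bearing carbon.

Step 9
Reactants: 12 tert-butyl (1R,2S)-2-methyl-3-oxo-2-(2-oxopropyl)cyclohexane-1-carboxylate
Product: 14 tert-butyl (7R,7aS)-7a-methyl-2-oxo-2,4,5,6,7,7a-hexahydro-1H-indene-7-carboxylate, via ketol 13 (not isolated)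
Conditions: KOtBu (cat.), tBuOH, 60 °C
Reagents that add atoms: none
Why: intramolecular aldol condensation (methyl-ketone enolate onto the ring ketone, then E1cB dehydration), a closure known for 2-methyl-2-(2-oxopropyl)cyclohexanone; the ester stays cis to the angular methyl, which is also its equatorial and more stable position.

Step 10
Reactants: 15 2-methylidenepropane-1,3-diol
Product: 16 2-{[(tert-butyldimethylsilyl)oxy]methyl}prop-2-en-1-ol
Conditions: NaH (1 equiv), THF, 0 °C; TBSCl
Reagents that add atoms: tert-butyl(chloro)dimethylsilane (CC(C)(C)[Si](C)(C)Cl)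
Why: monosilylation of the symmetrical diol through its sparingly soluble mono-alkoxide.

Step 11
Reactants: 16 2-{[(tert-butyldimethylsilyl)oxy]methyl}prop-2-en-1-ol
Product: 17 {[2-(bromomethyl)prop-2-en-1-yl]oxy}(tert-butyl)dimethylsilane
Conditions: CBr4, PPh3, CH2Cl2, 0 °C
Reagents that add atoms: tetrabromomethane (BrC(Br)(Br)Br)
Why: Appel bromination of the primary allylic alcohol under neutral conditions that keep the silyl ether.

Step 12
Reactants: 14 tert-butyl (7R,7aS)-7a-methyl-2-oxo-2,4,5,6,7,7a-hexahydro-1H-indene-7-carboxylate; 17 {[2-(bromomethyl)prop-2-en-1-yl]oxy}(tert-butyl)dimethylsilane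
Product: 18 tert-butyl (1R,7R,7aS)-1-(2-{[(tert-butyldimethylsilyl)oxy]methyl}prop-2-en-1-yl)-7a-methyl-2-oxo-2,4,5,6,7,7a-hexahydro-1H-indene-7-carboxylate
Conditions: LiN(iPr)2, THF, −78 °C; 17, DMPU, −78 → −20 °C; then K2CO3, MeOH, rt
Reagents that add atoms: none
Why: kinetic α′-deprotonation gives the cross-conjugated C1 enolate, which is allylated anti to C7 and its equatorial ester (syn to the angular methyl), and because C1 stays epimerisable the carbonate equilibration should funnel any epimer to this more stable (1R) isomer, as 17β-acyl groups are favoured in D-ring steroids.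

Step 13
Reactants: 18 tert-butyl (1R,7R,7aS)-1-(2-{[(tert-butyldimethylsilyl)oxy]methyl}prop-2-en-1-yl)-7a-methyl-2-oxo-2,4,5,6,7,7a-hexahydro-1H-indene-7-carboxylate
Product: 20 tert-butyl (1R,4S,7R,7aS)-1-(2-{[(tert-butyldimethylsilyl)oxy]methyl}prop-2-en-1-yl)-4-hydroxy-7a-methyl-2-oxo-2,4,5,6,7,7a-hexahydro-1H-indene-7-carboxylate, via silyl dienol ether 19 (not isolated)
Conditions: TBSOTf, Et3N, CH2Cl2, −78 → 0 °C; then mCPBA, CH2Cl2, −40 °C; dilute aq. citric acid work-up
Reagents that add atoms: 3-chloroperoxybenzoic acid (OOC(=O)c1cccc(Cl)c1)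
Why: vinylogous Rubottom oxidation, in which the linear silyloxy diene (γ-deprotonation at C4, the hindered tertiary C1–H being left alone) is epoxidised at its electron-rich C3a=C4 terminus and collapses to the γ-hydroxy enone, oxygen being delivered axially to C4 syn to the axial angular methyl as in the 6β-hydroxylation of steroidal 3,5-dienol ethers, which sets (4S).

Step 14
Reactants: 20 tert-butyl (1R,4S,7R,7aS)-1-(2-{[(tert-butyldimethylsilyl)oxy]methyl}prop-2-en-1-yl)-4-hydroxy-7a-methyl-2-oxo-2,4,5,6,7,7a-hexahydro-1H-indene-7-carboxylate; 21 prop-2-enoyl chloride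
Product: 22 tert-butyl (1R,4S,7R,7aS)-1-(2-{[(tert-butyldimethylsilyl)oxy]methyl}prop-2-en-1-yl)-7a-methyl-2-oxo-4-(prop-2-enoyloxy)-2,4,5,6,7,7a-hexahydro-1H-indene-7-carboxylate
Conditions: iPr2NEt, DMAP (cat.), CH2Cl2, −20 → 0 °C
Reagents that add atoms: none
Why: DMAP-catalysed O-acylation of the hindered axial allylic alcohol, with retention at C4 because the C–O bond is not touched.

Step 15
Reactants: 23 (4R)-4-benzyl-1,3-oxazolidin-2-one; 24 butanoyl chloride
Product: 25 (4R)-4-benzyl-3-butanoyl-1,3-oxazolidin-2-one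
Conditions: nBuLi, THF, −78 °C
Reagents that add atoms: none
Why: N-acylation of the lithiated oxazolidinone auxiliary.

Step 16
Reactants: 25 (4R)-4-benzyl-3-butanoyl-1,3-oxazolidin-2-one
Product: 26 (4R)-4-benzyl-3-[(2R)-2-methylbutanoyl]-1,3-oxazolidin-2-one
Conditions: NaN(SiMe3)2, THF, −78 °C; MeI
Reagents that add atoms: iodomethane (CI)
Why: auxiliary-controlled enolate alkylation, iodomethane attacking the chelated Z-enolate on the face opposite the benzyl group to set (2R).

Step 17
Reactants: 26 (4R)-4-benzyl-3-[(2R)-2-methylbutanoyl]-1,3-oxazolidin-2-one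
Product: 27 (2R)-2-methylbutan-1-ol
Conditions: LiBH4, Et2O, 0 °C
Reagents that add atoms: none
Why: reductive cleavage of the imide to the primary alcohol without enolising the α-stereocentre, the auxiliary being recovered.

Step 18
Reactants: 27 (2R)-2-methylbutan-1-ol; 28 ethyl 2-(triphenyl-λ5-phosphanylidene)propanoate
Product: 30 ethyl (2E,4R)-2,4-dimethylhex-2-enoate, via aldehyde 29 (not isolated)
Conditions: (COCl)2, DMSO, CH2Cl2, −78 °C; Et3N; then 28, −78 °C → rt
Reagents that add atoms: none
Why: Swern oxidation with in situ Wittig trapping avoids isolating the volatile, racemisation-prone α-branched aldehyde, and the stabilised ylide gives the E-trisubstituted enoate.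

Step 19
Reactants: 30 ethyl (2E,4R)-2,4-dimethylhex-2-enoate
Product: 31 (2E,4R)-2,4-dimethylhex-2-en-1-ol
Conditions: iBu2AlH, CH2Cl2, −78 °C
Reagents that add atoms: none
Why: 1,2-reduction of the enoate to the allylic alcohol with retention of alkene geometry.

Step 20
Reactants: 31 (2E,4R)-2,4-dimethylhex-2-en-1-ol
Product: 32 (2E,4R)-2,4-dimethylhex-2-enal
Conditions: MnO2, CH2Cl2, rt
Reagents that add atoms: none
Why: selective oxidation of the allylic alcohol on the MnO2 surface, without E/Z isomerisation or epimerisation of the γ-stereocentre.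

Step 21
Reactants: 32 (2E,4R)-2,4-dimethylhex-2-enal
Product: 33 (1E,3E,5R)-1-iodo-3,5-dimethylhepta-1,3-diene
Conditions: CrCl2, CHI3, THF/1,4-dioxane, 0 °C → rt
Reagents that add atoms: triiodomethane (IC(I)I)
Why: Takai iodo-olefination, which gives the new alkene as the E isomer and leaves the existing E alkene and the remote stereocentre untouched.

Step 22
Reactants: 22 tert-butyl (1R,4S,7R,7aS)-1-(2-{[(tert-butyldimethylsilyl)oxy]methyl}prop-2-en-1-yl)-7a-methyl-2-oxo-4-(prop-2-enoyloxy)-2,4,5,6,7,7a-hexahydro-1H-indene-7-carboxylate; 33 (1E,3E,5R)-1-iodo-3,5-dimethylhepta-1,3-diene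
Product: 34 tert-butyl (1R,4S,7R,7aS)-1-(2-{[(tert-butyldimethylsilyl)oxy]methyl}prop-2-en-1-yl)-4-{[(2E,4E,6E,8R)-6,8-dimethyldeca-2,4,6-trienoyl]oxy}-7a-methyl-2-oxo-2,4,5,6,7,7a-hexahydro-1H-indene-7-carboxylate
Conditions: Pd(OAc)2 (10 mol %), nBu4NCl, K2CO3, DMF, 25 °C, dark
Reagents that add atoms: none
Why: Heck reaction: Pd(OAc)2 is reduced in situ to chloride-stabilised zerovalent palladium, which inserts into the C–I bond of 33 with retention of the (1E,3E) geometry; the dienyl–palladium species adds syn across the acrylate C2′=C3′ of 22, carbon going to the unsubstituted terminus C3′, and syn β-hydride elimination releases the alkene while K2CO3 returns the palladium hydride to the zerovalent state. The closest known reaction type is the phosphine-free, phase-transfer Heck coupling of alkenyl iodides with acrylate esters, which gives (2E,4E)-dienoates with retention at the iodide. No ring is closed and no stereocentre is formed; the only new stereo-element, the C2′=C3′ geometry, is set as E by the syn-insertion/syn-elimination sequence, while 4′E, 6′E and 8′R come unchanged from 33 and C1, C4, C7 and C7a from 22. The step needs chemoselectivity for the acrylate over the trisubstituted enone C3=C3a, the 1,1-disubstituted side-chain alkene and the newly formed triene, and it needs the allylic C4–O ester not to ionise to a π-allylpalladium species. The first is secured because the acrylate is the only monosubstituted electron-poor alkene present, the second by the phosphine-free catalyst at room temperature, where oxidative addition to the alkenyl iodide should consume zerovalent palladium much faster than carboxylate ionisation. The three-carbon acrylate on O–C4 is thus turned in one operation into the complete (2′E,4′E,6′E,8′R)-trienoate.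

Step 23
Reactants: 34 tert-butyl (1R,4S,7R,7aS)-1-(2-{[(tert-butyldimethylsilyl)oxy]methyl}prop-2-en-1-yl)-4-{[(2E,4E,6E,8R)-6,8-dimethyldeca-2,4,6-trienoyl]oxy}-7a-methyl-2-oxo-2,4,5,6,7,7a-hexahydro-1H-indene-7-carboxylate
Product: 35 (1R,4S,7R,7aS)-4-{[(2E,4E,6E,8R)-6,8-dimethyldeca-2,4,6-trienoyl]oxy}-1-[2-(hydroxymethyl)prop-2-en-1-yl]-7a-methyl-2-oxo-2,4,5,6,7,7a-hexahydro-1H-indene-7-carboxylic acid
Conditions: CF3CO2H/CH2Cl2/H2O, 0 °C
Reagents that add atoms: none
Why: acidolysis of the tert-butyl ester (alkyl–oxygen cleavage) and of the primary silyl ether, the allylic C4 ester being safe because its cation would be conjugated to the C2 carbonyl; no stereocentre is affected.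

Step 24
Reactants: 35 (1R,4S,7R,7aS)-4-{[(2E,4E,6E,8R)-6,8-dimethyldeca-2,4,6-trienoyl]oxy}-1-[2-(hydroxymethyl)prop-2-en-1-yl]-7a-methyl-2-oxo-2,4,5,6,7,7a-hexahydro-1H-indene-7-carboxylic acid
Product: 36 (1R,4S,7R,7aS)-4-{[(2E,4E,6E,8R)-6,8-dimethyldeca-2,4,6-trienoyl]oxy}-1-(2-formylprop-2-en-1-yl)-7a-methyl-2-oxo-2,4,5,6,7,7a-hexahydro-1H-indene-7-carboxylic acid
Conditions: TEMPO (cat.), PhI(OAc)2, CH2Cl2, rt
Reagents that add atoms: none
Why: oxoammonium-mediated oxidation selective for the primary allylic alcohol, which tolerates the free carboxylic acid and stops at the aldehyde in the absence of water.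

**Compound list**
1 | 1,1-dimethoxypropan-2-one | CC(=O)C(OC)OC | starting material
2 | tert-butyl 2-(diethoxyphosphoryl)acetate | CCOP(=O)(CC(=O)OC(C)(C)C)OCC | starting material
3 | tert-butyl (2E)-4,4-dimethoxy-3-methylbut-2-enoate | COC(OC)/C(C)=C/C(=O)OC(C)(C)C | intermediate
4 | tert-butyl (2E)-3-methyl-4-oxobut-2-enoate | O=C/C(C)=C/C(=O)OC(C)(C)C | intermediate
5 | (2E)-but-2-enal | C/C=C/C=O | starting material
6 | [(1E)-buta-1,3-dien-1-yloxy](tert-butyl)dimethylsilane | C=C/C=C/O[Si](C)(C)C(C)(C)C | intermediate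
7 | tert-butyl (1R,5R,6S)-5-[(tert-butyldimethylsilyl)oxy]-6-formyl-6-methylcyclohex-3-ene-1-carboxylate | [C@@H]1(O[Si](C)(C)C(C)(C)C)C=CC[C@@H](C(=O)OC(C)(C)C)[C@@]1(C=O)C | intermediate
8 | tert-butyl (1R,2S,3R)-3-[(tert-butyldimethylsilyl)oxy]-2-formyl-2-methylcyclohexane-1-carboxylate | [C@@H]1(O[Si](C)(C)C(C)(C)C)CCC[C@@H](C(=O)OC(C)(C)C)[C@@]1(C=O)C | intermediate
9 | tert-butyl (1R,2S,3R)-3-[(tert-butyldimethylsilyl)oxy]-2-(2-methoxyethenyl)-2-methylcyclohexane-1-carboxylate (E/Z mixture) | [C@@H]1(O[Si](C)(C)C(C)(C)C)CCC[C@@H](C(=O)OC(C)(C)C)[C@@]1(C=COC)C | intermediate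
10 | tert-butyl (3aS,4R,7aR)-2-hydroxy-3a-methyloctahydro-1-benzofuran-4-carboxylate (both anomers) | [C@@H]1(O2)CCC[C@@H](C(=O)OC(C)(C)C)[C@@]1(CC2O)C | intermediate
11 | tert-butyl (1R,2S,3R)-3-hydroxy-2-(2-hydroxypropyl)-2-methylcyclohexane-1-carboxylate (both carbinol epimers) | [C@@H]1(O)CCC[C@@H](C(=O)OC(C)(C)C)[C@@]1(CC(C)O)C | intermediate
12 | tert-butyl (1R,2S)-2-methyl-3-oxo-2-(2-oxopropyl)cyclohexane-1-carboxylate | O=C1CCC[C@@H](C(=O)OC(C)(C)C)[C@@]1(CC(C)=O)C | intermediate
13 | tert-butyl (3aR,7R,7aS)-3a-hydroxy-7a-methyl-2-oxooctahydro-1H-indene-7-carboxylate | C1C(=O)C[C@]2(O)CCC[C@@H](C(=O)OC(C)(C)C)[C@@]21C | intermediate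
14 | tert-butyl (7R,7aS)-7a-methyl-2-oxo-2,4,5,6,7,7a-hexahydro-1H-indene-7-carboxylate | C1C(=O)C=C2CCC[C@@H](C(=O)OC(C)(C)C)[C@@]21C | intermediate
15 | 2-methylidenepropane-1,3-diol | C=C(CO)CO | starting material
16 | 2-{[(tert-butyldimethylsilyl)oxy]methyl}prop-2-en-1-ol | C=C(CO)CO[Si](C)(C)C(C)(C)C | intermediate
17 | {[2-(bromomethyl)prop-2-en-1-yl]oxy}(tert-butyl)dimethylsilane | C=C(CBr)CO[Si](C)(C)C(C)(C)C | intermediate
18 | tert-butyl (1R,7R,7aS)-1-(2-{[(tert-butyldimethylsilyl)oxy]methyl}prop-2-en-1-yl)-7a-methyl-2-oxo-2,4,5,6,7,7a-hexahydro-1H-indene-7-carboxylate | C=C(CO[Si](C)(C)C(C)(C)C)C[C@H]1C(=O)C=C2CCC[C@@H](C(=O)OC(C)(C)C)[C@@]21C | intermediate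
19 | tert-butyl (1R,7R,7aS)-2-[(tert-butyldimethylsilyl)oxy]-1-(2-{[(tert-butyldimethylsilyl)oxy]methyl}prop-2-en-1-yl)-7a-methyl-5,6,7,7a-tetrahydro-1H-indene-7-carboxylate | C=C(CO[Si](C)(C)C(C)(C)C)C[C@H]1C(O[Si](C)(C)C(C)(C)C)=CC2=CCC[C@@H](C(=O)OC(C)(C)C)[C@@]21C | intermediate
20 | tert-butyl (1R,4S,7R,7aS)-1-(2-{[(tert-butyldimethylsilyl)oxy]methyl}prop-2-en-1-yl)-4-hydroxy-7a-methyl-2-oxo-2,4,5,6,7,7a-hexahydro-1H-indene-7-carboxylate | C=C(CO[Si](C)(C)C(C)(C)C)C[C@H]1C(=O)C=C2[C@@H](O)CC[C@@H](C(=O)OC(C)(C)C)[C@@]21C | intermediate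
21 | prop-2-enoyl chloride | C=CC(=O)Cl | starting material
22 | tert-butyl (1R,4S,7R,7aS)-1-(2-{[(tert-butyldimethylsilyl)oxy]methyl}prop-2-en-1-yl)-7a-methyl-2-oxo-4-(prop-2-enoyloxy)-2,4,5,6,7,7a-hexahydro-1H-indene-7-carboxylate | C=C(CO[Si](C)(C)C(C)(C)C)C[C@H]1C(=O)C=C2[C@@H](OC(=O)C=C)CC[C@@H](C(=O)OC(C)(C)C)[C@@]21C | intermediate
23 | (4R)-4-benzyl-1,3-oxazolidin-2-one | O=C1N[C@H](Cc2ccccc2)CO1 | starting material
24 | butanoyl chloride | CCCC(=O)Cl | starting material
25 | (4R)-4-benzyl-3-butanoyl-1,3-oxazolidin-2-one | CCCC(=O)N1[C@H](Cc2ccccc2)COC1=O | intermediate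
26 | (4R)-4-benzyl-3-[(2R)-2-methylbutanoyl]-1,3-oxazolidin-2-one | CC[C@@H](C)C(=O)N1[C@H](Cc2ccccc2)COC1=O | intermediate
27 | (2R)-2-methylbutan-1-ol | CC[C@@H](C)CO | intermediate
28 | ethyl 2-(triphenyl-λ5-phosphanylidene)propanoate | CCOC(=O)C(C)=P(c1ccccc1)(c1ccccc1)c1ccccc1 | starting material
29 | (2R)-2-methylbutanal | CC[C@@H](C)C=O | intermediate
30 | ethyl (2E,4R)-2,4-dimethylhex-2-enoate | CCOC(=O)/C(C)=C/[C@H](C)CC | intermediate
31 | (2E,4R)-2,4-dimethylhex-2-en-1-ol | OC/C(C)=C/[C@H](C)CC | intermediate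
32 | (2E,4R)-2,4-dimethylhex-2-enal | O=C/C(C)=C/[C@H](C)CC | intermediate
33 | (1E,3E,5R)-1-iodo-3,5-dimethylhepta-1,3-diene | I/C=C/C(C)=C/[C@H](C)CC | intermediate
34 | tert-butyl (1R,4S,7R,7aS)-1-(2-{[(tert-butyldimethylsilyl)oxy]methyl}prop-2-en-1-yl)-4-{[(2E,4E,6E,8R)-6,8-dimethyldeca-2,4,6-trienoyl]oxy}-7a-methyl-2-oxo-2,4,5,6,7,7a-hexahydro-1H-indene-7-carboxylate | C=C(CO[Si](C)(C)C(C)(C)C)C[C@H]1C(=O)C=C2[C@@H](OC(=O)/C=C/C=C/C(C)=C/[C@H](C)CC)CC[C@@H](C(=O)OC(C)(C)C)[C@@]21C | intermediate
35 | (1R,4S,7R,7aS)-4-{[(2E,4E,6E,8R)-6,8-dimethyldeca-2,4,6-trienoyl]oxy}-1-[2-(hydroxymethyl)prop-2-en-1-yl]-7a-methyl-2-oxo-2,4,5,6,7,7a-hexahydro-1H-indene-7-carboxylic acid | C=C(CO)C[C@H]1C(=O)C=C2[C@@H](OC(=O)/C=C/C=C/C(C)=C/[C@H](C)CC)CC[C@@H](C(=O)O)[C@@]21C | intermediate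
36 | (1R,4S,7R,7aS)-4-{[(2E,4E,6E,8R)-6,8-dimethyldeca-2,4,6-trienoyl]oxy}-1-(2-formylprop-2-en-1-yl)-7a-methyl-2-oxo-2,4,5,6,7,7a-hexahydro-1H-indene-7-carboxylic acid | C=C(C=O)C[C@H]1C(=O)C=C2[C@@H](OC(=O)/C=C/C=C/C(C)=C/[C@H](C)CC)CC[C@@H](C(=O)O)[C@@]21C | target

**Step count and risks**
Total step count: 24. Longest linear sequence: 14 steps (steps 1, 2, 4 to 9, 12 to 14, 22 to 24).

Steps most likely to fail:

Step 13. The peracid may approach the dienol ether from the face anti to the angular methyl (steric approach winning over the axial approach), giving the C4 epimer, or may attack C3.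

Step 4. The silyl dienol ether may transfer silicon to the acid-activated formyl group (vinylogous aldol-type addition), may be destroyed by the acidic catalyst, or the catalyst may discriminate the enal faces poorly. Fallback, from 4 and 5 to 10, with auxiliary control in place of catalyst control: crotonaldehyde 5 is O-acylated as its potassium dienolate (KOtBu, then (S)-O-methylmandeloyl chloride) to the dienyl mandelate F1, a diene that cannot transfer silicon; BF3·OEt2-promoted cycloaddition with 4 should give the cyclohexene mandelate F2 with the ester auxiliary directing the facial approach (the enantiomeric auxiliary is taken if the sense proves opposite); hydrogenation gives the saturated aldehyde F3, methoxymethylenation gives the enol ether F4, K2CO3/MeOH removes the auxiliary to give the hydroxy enol ether F5, and dilute aqueous HCl closes the route at lactol 10.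

Step 22. Zerovalent palladium may ionise the allylic C4–O ester (π-allyl formation with loss or scrambling of the acyloxy group), may insert into other alkenes of substrate or product, or palladium hydride re-addition may erode the alkene geometry. Fallback, from 20 and 33 to 34, by a palladium-free Stille-type coupling: 20 is esterified with (2E)-3-iodoprop-2-enoic acid (DCC, DMAP) to the iodoacrylate F6; 33 is converted by iodine–lithium exchange (t-BuLi, −78 °C) and Bu3SnCl into the dienylstannane F7; Cu(O2CC4H3S) (copper thiophene-2-carboxylate) in N-methylpyrrolidone at 0 °C joins the two with retention at both alkenes, so that no zerovalent palladium meets the allylic ester.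

**Further compounds**
F1 | step 4 | (1E)-buta-1,3-dien-1-yl (2S)-2-methoxy-2-phenylacetate | C=C/C=C/OC(=O)[C@@H](OC)c1ccccc1
F2 | step 4 | tert-butyl (1R,5R,6S)-6-formyl-5-{[(2S)-2-methoxy-2-phenylacetyl]oxy}-6-methylcyclohex-3-ene-1-carboxylate | [C@@H]1(OC(=O)[C@@H](OC)c2ccccc2)C=CC[C@@H](C(=O)OC(C)(C)C)[C@@]1(C=O)C
F3 | step 4 | tert-butyl (1R,2S,3R)-2-formyl-3-{[(2S)-2-methoxy-2-phenylacetyl]oxy}-2-methylcyclohexane-1-carboxylate | [C@@H]1(OC(=O)[C@@H](OC)c2ccccc2)CCC[C@@H](C(=O)OC(C)(C)C)[C@@]1(C=O)C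
F4 | step 4 | tert-butyl (1R,2S,3R)-2-(2-methoxyethenyl)-3-{[(2S)-2-methoxy-2-phenylacetyl]oxy}-2-methylcyclohexane-1-carboxylate | [C@@H]1(OC(=O)[C@@H](OC)c2ccccc2)CCC[C@@H](C(=O)OC(C)(C)C)[C@@]1(C=COC)C
F5 | step 4 | tert-butyl (1R,2S,3R)-3-hydroxy-2-(2-methoxyethenyl)-2-methylcyclohexane-1-carboxylate | [C@@H]1(O)CCC[C@@H](C(=O)OC(C)(C)C)[C@@]1(C=COC)C
F6 | step 22 | tert-butyl (1R,4S,7R,7aS)-1-(2-{[(tert-butyldimethylsilyl)oxy]methyl}prop-2-en-1-yl)-4-{[(2E)-3-iodoprop-2-enoyl]oxy}-7a-methyl-2-oxo-2,4,5,6,7,7a-hexahydro-1H-indene-7-carboxylate | C=C(CO[Si](C)(C)C(C)(C)C)C[C@H]1C(=O)C=C2[C@@H](OC(=O)/C=C/I)CC[C@@H](C(=O)OC(C)(C)C)[C@@]21C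
F7 | step 22 | tributyl[(1E,3E,5R)-3,5-dimethylhepta-1,3-dien-1-yl]stannane | CCCC[Sn](CCCC)(CCCC)/C=C/C(C)=C/[C@H](C)CC
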